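**Plan**

- Retrosynthesis: the two enoate C–O bonds at O3 and O5 are cut first, the C3 carbinol is taken back to a ketone and the C1=C2 alkene to a C1 carbinol; the ring bond C1–C2 is then cut (retro-aldol) to an acyclic 2,6-diketo ester, which is cut at chain C4–C5 (intermolecular aldol) and at C3–C(vinyl) (SN2′).
- Forward: SN2′ vinylation and ozonolysis give a five-carbon aldehyde; a syn-aldol with silyloxyacetone completes the seven-carbon chain; a second ozonolysis unmasks the α-keto ester; the only ring then closes by the intramolecular aldol (chain C2, C7, C6, C5, C4, C3 become ring C1 to C6).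
- Enabling feature: with the ring numbered C1 (ester-bearing alkene carbon), C2 (alkene CH), C3–C5 (oxygenated carbons) and C6 (CH2), the C1–C2 bond joins the carboxyl-bearing carbon to the carbon α to the C3 oxygen, so an open-chain methyl ketone (C2/C3) and α-keto ester (C1) close the six-membered carbocycle.
- Stereochemistry: C4 and C5 come from the amino-acid-catalysed syn-aldol (D-threo); C3 comes from a hydroxyl-directed reduction anti to the C5 hydroxyl, hence cis to O4; the C1 carbinol of the key step is erased by dehydration; the E-enoate geometry is bought with the acid.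
- Oxygen differentiation: the TBS ether brought in with the aldol donor marks O4 to the end. A temporary TES ether on O5 prevents lactonisation and β-elimination at the keto ester stage and keeps the dehydration selective; it is removed before the reduction so that O3 and O5 are acylated together.

Key step: step 6

Assumption: the O-tert-butyl-D-threonine-catalysed aldol is taken to show, with the aliphatic acceptor 5, the same sense of induction established for this catalyst class with protected hydroxy ketones (D-catalyst gives the D-threo, 4R,5S adduct).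

**Step 1**
Reactants: 1 methyl 2-(bromomethyl)acrylate; 2 vinylmagnesium bromide
Product: 3 methyl 2-methylidenepent-4-enoate
Conditions: CuI (10 mol %), THF, −78 → −30 °C
Reagents that add atoms: none
Why: Copper-catalysed SN2′ allylic substitution of a 2-(bromomethyl)acrylate by a Grignard reagent is a standard route to 2-substituted acrylates, and no stereocentre is formed.

**Step 2**
Reactants: 3 methyl 2-methylidenepent-4-enoate
Product: 5 methyl 2-methylidene-4-oxobutanoate, via ozonide 4 (not isolated)
Conditions: O3 (1.0 equiv, Sudan Red 7B end point), CH2Cl2, −78 °C; then Me2S, −78 °C → rt; water wash; used at once as a cold solution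
Reagents that add atoms: ozone, [O-][O+]=O
Why: Chemoselective ozonolysis should work because electrophilic ozone cleaves the isolated monosubstituted alkene much faster than the electron-poor acrylate alkene, and the aldehyde is not purified because its double bond can move into conjugation.

**Step 3**
Reactants: 5 methyl 2-methylidene-4-oxobutanoate; 6 1-[(tert-butyldimethylsilyl)oxy]propan-2-one
Product: 7 methyl (4R,5S)-5-[(tert-butyldimethylsilyl)oxy]-4-hydroxy-2-methylidene-6-oxoheptanoate
Conditions: O-tert-butyl-D-threonine (20 mol %), 6 (5 equiv), NMP, H2O (3 equiv), 4 °C; 5 added slowly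
Reagents that add atoms: none
Why: In this primary-amine (enamine) catalysed direct aldol addition the catalyst condenses with 6 on its oxygenated side to a (Z)-enamine held by an N–H···O hydrogen bond, and its carboxylic-acid-directed addition to the aldehyde gives the syn adduct, the D-catalyst setting chain C4 (R) and C5 (S), the future ring C5 and C4.

**Step 4**
Reactants: 7 methyl (4R,5S)-5-[(tert-butyldimethylsilyl)oxy]-4-hydroxy-2-methylidene-6-oxoheptanoate
Product: 8 methyl (4R,5S)-5-[(tert-butyldimethylsilyl)oxy]-2-methylidene-6-oxo-4-[(triethylsilyl)oxy]heptanoate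
Conditions: TESCl, imidazole, DMF, 0 °C
Reagents that add atoms: chlorotriethylsilane (TESCl), CC[Si](Cl)(CC)CC
Why: Silylation of a secondary β-hydroxyl is routine, and the TES ether blocks lactonisation onto the ester and retro-aldol while remaining removable in the presence of the TBS ether.

**Step 5**
Reactants: 8 methyl (4R,5S)-5-[(tert-butyldimethylsilyl)oxy]-2-methylidene-6-oxo-4-[(triethylsilyl)oxy]heptanoate
Product: 10 methyl (4R,5S)-5-[(tert-butyldimethylsilyl)oxy]-2,6-dioxo-4-[(triethylsilyl)oxy]heptanoate, via ozonide 9 (not isolated)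
Conditions: O3, CH2Cl2, −78 °C; then Me2S, −78 °C → rt; water wash, azeotropic drying
Reagents that add atoms: ozone, [O-][O+]=O
Why: Ozonolysis of a 2-alkylacrylate with reductive work-up is the standard unmasking of 3-deoxy-2-ulosonic esters, and the silyl ethers and the saturated ketone are inert to ozone at −78 °C.

**Step 6**
Reactants: 10 methyl (4R,5S)-5-[(tert-butyldimethylsilyl)oxy]-2,6-dioxo-4-[(triethylsilyl)oxy]heptanoate
Product: 11 methyl (4S,5R)-4-[(tert-butyldimethylsilyl)oxy]-1-hydroxy-3-oxo-5-[(triethylsilyl)oxy]cyclohexane-1-carboxylate (both C1 epimers; a protected methyl 3-dehydroquinate)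
Conditions: Et3N (0.2 equiv), CH2Cl2, 0 °C → rt
Reagents that add atoms: none
Why: Triethylamine reversibly deprotonates the C7 methyl group of the silyloxy ketone, and the enolate adds to the C2 carbonyl of the α-keto ester, the most electrophilic carbonyl of 10, to give the tertiary α-hydroxy ester 11 (chain C2 and C7 become ring C1 and C2). The closest known reaction type is the intramolecular aldol addition of a 1,5-dicarbonyl compound, here the non-enzymatic counterpart of the ring closure that turns the open-chain 2,6-diketo acid into 3-dehydroquinate. The cyclohexane ring closes in the 6-(enolexo)-exo-trig mode through a chair in which the trans silyloxy groups at ring C4 and C5 are equatorial. The one new stereocentre, the C1 carbinol, is not controlled and needs no control because step 7 removes it, while C4 and C5 are carried over unchanged from step 3. The selectivity needed is constitutional: only the C7 enolate/C2 carbonyl pairing can form a six-membered ring (enolates at C3 or C5 could only close four-membered rings), and the keto ester has no α-hydrogen on its ester side. The TES ether rules out lactonisation and retro-aldol through the chain O4, and a weak amine at low temperature should keep E1cB loss of that silyloxy group and epimerisation at C5 slower than addition to the activated carbonyl.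

**Step 7**
Reactants: 11 methyl (4S,5R)-4-[(tert-butyldimethylsilyl)oxy]-1-hydroxy-3-oxo-5-[(triethylsilyl)oxy]cyclohexane-1-carboxylate
Product: 13 methyl (4S,5R)-4-[(tert-butyldimethylsilyl)oxy]-3-oxo-5-[(triethylsilyl)oxy]cyclohex-1-ene-1-carboxylate, via tertiary trifluoroacetate 12 (not isolated)
Conditions: (CF3CO)2O, pyridine, CH2Cl2, 0 °C; then Et3N, 0 °C
Reagents that add atoms: none
Why: Activation of the only free (tertiary) hydroxyl as its trifluoroacetate and E1cB elimination through the C3 ketone enolate (C2–H) is a standard aldol dehydration that can only give the C1=C2 enone and erases the C1 stereocentre.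

**Step 8**
Reactants: 13 methyl (4S,5R)-4-[(tert-butyldimethylsilyl)oxy]-3-oxo-5-[(triethylsilyl)oxy]cyclohex-1-ene-1-carboxylate
Product: 14 methyl (4S,5R)-4-[(tert-butyldimethylsilyl)oxy]-5-hydroxy-3-oxocyclohex-1-ene-1-carboxylate
Conditions: PPTS (0.2 equiv), MeOH/CH2Cl2, 0 °C
Reagents that add atoms: none
Why: Acid-catalysed methanolysis cleaves a secondary triethylsilyl ether far faster than a secondary tert-butyldimethylsilyl ether (selective silyl ether cleavage), freeing only O5.

**Step 9**
Reactants: 14 methyl (4S,5R)-4-[(tert-butyldimethylsilyl)oxy]-5-hydroxy-3-oxocyclohex-1-ene-1-carboxylate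
Product: 15 methyl (3R,4S,5R)-4-[(tert-butyldimethylsilyl)oxy]-3,5-dihydroxycyclohex-1-ene-1-carboxylate (methyl 4-O-TBS-shikimate)
Conditions: Me4NBH(OAc)3, AcOH/MeCN (1:1), −30 °C
Reagents that add atoms: none
Why: In this hydroxyl-directed (Evans–Saksena) reduction the C5 hydroxyl binds boron and delivers hydride to the same face of the C3 carbonyl, giving the 1,3-anti diol, that is the 3R alcohol cis to the C4 silyl ether, while the triacetoxyborohydride leaves ester and alkene untouched.

**Step 10**
Reactants: 15 methyl (3R,4S,5R)-4-[(tert-butyldimethylsilyl)oxy]-3,5-dihydroxycyclohex-1-ene-1-carboxylate; 16 (E)-3-methylpent-2-enoic acid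
Product: 18 methyl (3R,4S,5R)-4-[(tert-butyldimethylsilyl)oxy]-3,5-bis{[(2E)-3-methylpent-2-enoyl]oxy}cyclohex-1-ene-1-carboxylate, via O-acylisourea 17 (not isolated)
Conditions: 16 (3 equiv), DCC (3 equiv), DMAP (0.3 equiv), CH2Cl2, 0 °C → rt
Reagents that add atoms: none
Why: Steglich esterification acylates both secondary hydroxyls while the silyl ether keeps O4 blocked, and the absence of a strong base avoids vinylketene formation, so the E geometry of the enoate should be retained.

**Step 11**
Reactants: 18 methyl (3R,4S,5R)-4-[(tert-butyldimethylsilyl)oxy]-3,5-bis{[(2E)-3-methylpent-2-enoyl]oxy}cyclohex-1-ene-1-carboxylate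
Product: 19 methyl (3R,4S,5R)-4-hydroxy-3,5-bis{[(2E)-3-methylpent-2-enoyl]oxy}cyclohex-1-ene-1-carboxylate (CNP0268575.1)
Conditions: HF·pyridine, pyridine, THF, 0 °C → rt
Reagents that add atoms: none
Why: Fluoride desilylation under acidic, buffered conditions removes the TBS group without the base-induced acyl migration to O4 that an alkoxide-generating fluoride source could cause.

**Compound list**

1 | methyl 2-(bromomethyl)acrylate | COC(=O)C(=C)CBr | starting material
2 | vinylmagnesium bromide | C=C[Mg]Br | starting material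
3 | methyl 2-methylidenepent-4-enoate | COC(=O)C(=C)CC=C | intermediate
4 | methyl 2-[(1,2,4-trioxolan-3-yl)methyl]acrylate (ozonide of 3) | COC(=O)C(=C)CC1OCOO1 | intermediate
5 | methyl 2-methylidene-4-oxobutanoate | COC(=O)C(=C)CC=O | intermediate
6 | 1-[(tert-butyldimethylsilyl)oxy]propan-2-one | CC(=O)CO[Si](C)(C)C(C)(C)C | starting material
7 | methyl (4R,5S)-5-[(tert-butyldimethylsilyl)oxy]-4-hydroxy-2-methylidene-6-oxoheptanoate | COC(=O)C(=C)C[C@@H](O)[C@H](O[Si](C)(C)C(C)(C)C)C(C)=O | intermediate
8 | methyl (4R,5S)-5-[(tert-butyldimethylsilyl)oxy]-2-methylidene-6-oxo-4-[(triethylsilyl)oxy]heptanoate | COC(=O)C(=C)C[C@@H](O[Si](CC)(CC)CC)[C@H](O[Si](C)(C)C(C)(C)C)C(C)=O | intermediate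
9 | ozonide of 8 (methyl 3-substituted 1,2,4-trioxolane-3-carboxylate, ring carbon epimers) | COC(=O)C1(C[C@@H](O[Si](CC)(CC)CC)[C@H](O[Si](C)(C)C(C)(C)C)C(C)=O)OCOO1 | intermediate
10 | methyl (4R,5S)-5-[(tert-butyldimethylsilyl)oxy]-2,6-dioxo-4-[(triethylsilyl)oxy]heptanoate | COC(=O)C(=O)C[C@@H](O[Si](CC)(CC)CC)[C@H](O[Si](C)(C)C(C)(C)C)C(C)=O | intermediate
11 | methyl (4S,5R)-4-[(tert-butyldimethylsilyl)oxy]-1-hydroxy-3-oxo-5-[(triethylsilyl)oxy]cyclohexane-1-carboxylate (C1 epimers) | COC(=O)C1(O)CC(=O)[C@@H](O[Si](C)(C)C(C)(C)C)[C@H](O[Si](CC)(CC)CC)C1 | intermediate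
12 | 1-O-trifluoroacetate of 11 (C1 epimers) | COC(=O)C1(OC(=O)C(F)(F)F)CC(=O)[C@@H](O[Si](C)(C)C(C)(C)C)[C@H](O[Si](CC)(CC)CC)C1 | intermediate
13 | methyl (4S,5R)-4-[(tert-butyldimethylsilyl)oxy]-3-oxo-5-[(triethylsilyl)oxy]cyclohex-1-ene-1-carboxylate | COC(=O)C1=CC(=O)[C@@H](O[Si](C)(C)C(C)(C)C)[C@H](O[Si](CC)(CC)CC)C1 | intermediate
14 | methyl (4S,5R)-4-[(tert-butyldimethylsilyl)oxy]-5-hydroxy-3-oxocyclohex-1-ene-1-carboxylate | COC(=O)C1=CC(=O)[C@@H](O[Si](C)(C)C(C)(C)C)[C@H](O)C1 | intermediate
15 | methyl (3R,4S,5R)-4-[(tert-butyldimethylsilyl)oxy]-3,5-dihydroxycyclohex-1-ene-1-carboxylate | O[C@@H]1C=C(C(=O)OC)C[C@@H](O)[C@@H]1O[Si](C)(C)C(C)(C)C | intermediate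
16 | (E)-3-methylpent-2-enoic acid | CC/C(C)=C/C(=O)O | starting material
17 | O-[(E)-3-methylpent-2-enoyl]-N,N'-dicyclohexylisourea | CC/C(C)=C/C(=O)OC(=NC1CCCCC1)NC1CCCCC1 | intermediate
18 | methyl (3R,4S,5R)-4-[(tert-butyldimethylsilyl)oxy]-3,5-bis{[(2E)-3-methylpent-2-enoyl]oxy}cyclohex-1-ene-1-carboxylate | CC/C(C)=C/C(=O)O[C@@H]1C=C(C(=O)OC)C[C@@H](OC(=O)/C=C(\C)CC)[C@@H]1O[Si](C)(C)C(C)(C)C | intermediate
19 | methyl (3R,4S,5R)-4-hydroxy-3,5-bis{[(2E)-3-methylpent-2-enoyl]oxy}cyclohex-1-ene-1-carboxylate | CC/C(C)=C/C(=O)O[C@@H]1C=C(C(=O)OC)C[C@@H](OC(=O)/C=C(\C)CC)[C@@H]1O | target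

**Step count and risks**

Total step count: 11. Longest linear sequence: 11 steps (1 and 2 to 19).

Steps most likely to fail:

1. Step 3. The double bond of the β,γ-unsaturated aldehyde may migrate into conjugation, or the aldehyde may self-condense, under amine catalysis faster than the cross-aldol proceeds; syn and enantioselectivity may also erode with an unbranched aliphatic acceptor. The fallback sets out from 5 and returns at 7, forming the same C4–C5 bond by a Lewis-acid-mediated Mukaiyama aldol with no amine present. Commercial ethyl (tert-butyldimethylsilyloxy)acetate is converted with EtSH/AlMe3 into S-ethyl 2-[(tert-butyldimethylsilyl)oxy]ethanethioate F1. LDA/TMSCl then gives the silyl ketene acetal (Z)-2-[(tert-butyldimethylsilyl)oxy]-1-(ethylsulfanyl)-1-[(trimethylsilyl)oxy]ethene F2. Addition of F2 to 5 is mediated by Sn(OTf)2 (divalent tin), Bu2Sn(OAc)2 and a proline-derived chiral diamine in CH2Cl2 at −78 °C; the diamine is (S)-1-methyl-2-(piperidin-1-ylmethyl)pyrrolidine or its enantiomer, whichever delivers the 2S,3R sense. This should give the syn adduct S-ethyl (2S,3R)-2-[(tert-butyldimethylsilyl)oxy]-3-hydroxy-5-(methoxycarbonyl)hex-5-enethioate F3. Fukuyama coupling of F3 (MeZnI, PdCl2(PPh3)2, toluene) turns the thioester into the methyl ketone, which is 7.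

2. Step 6. Enolisation of the keto ester at C3 with E1cB loss of the neighbouring silyloxy group, or epimerisation at C5, may compete with ring closure under amine base. The fallback sets out from 8 and returns at 11, closing the same C1–C2 bond with a regiodefined zinc enolate in a neutral medium. Kinetic deprotonation of the methyl ketone of 8 (LiHMDS, THF, −78 °C) and bromination of the lithium enolate with NBS should give methyl (4R,5S)-7-bromo-5-[(tert-butyldimethylsilyl)oxy]-2-methylidene-6-oxo-4-[(triethylsilyl)oxy]heptanoate F4. Ozonolysis in the presence of pyridine (O3, pyridine, CH2Cl2, −78 °C), which needs no reducing agent that could attack the bromide, unmasks the keto ester to methyl (4R,5S)-7-bromo-5-[(tert-butyldimethylsilyl)oxy]-2,6-dioxo-4-[(triethylsilyl)oxy]heptanoate F5. Activated zinc in THF at 0 °C then forms the zinc enolate at C7 only, and an intramolecular Reformatsky-type addition to the keto ester carbonyl gives 11.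

3. Step 9. Hydride may be delivered intermolecularly (axial attack, giving the C3 epimer) instead of from the boron-bound C5 oxygen, so facial selectivity may be poor. The fallback sets out from 13 and returns at 18, using inversion instead of directed delivery. Luche reduction of 13 (NaBH4, CeCl3·7H2O, MeOH, −78 °C) is expected to give mainly the all-equatorial alcohol methyl (3S,4R,5R)-4-[(tert-butyldimethylsilyl)oxy]-3-hydroxy-5-[(triethylsilyl)oxy]cyclohex-1-ene-1-carboxylate F6. Mitsunobu esterification of F6 with acid 16 (PPh3, DIAD, toluene, 0 °C) installs the C3 ester with inversion, giving methyl (3R,4R,5R)-4-[(tert-butyldimethylsilyl)oxy]-3-{[(2E)-3-methylpent-2-enoyl]oxy}-5-[(triethylsilyl)oxy]cyclohex-1-ene-1-carboxylate F7. PPTS in MeOH removes the TES group to give methyl (3R,4S,5R)-4-[(tert-butyldimethylsilyl)oxy]-5-hydroxy-3-{[(2E)-3-methylpent-2-enoyl]oxy}cyclohex-1-ene-1-carboxylate F8. Steglich acylation of the C5 hydroxyl of F8 with 16 (DCC, DMAP, through 17) gives 18.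

**Further compounds**

F1 | step 3 | S-ethyl 2-[(tert-butyldimethylsilyl)oxy]ethanethioate | CCSC(=O)CO[Si](C)(C)C(C)(C)C
F2 | step 3 | (Z)-2-[(tert-butyldimethylsilyl)oxy]-1-(ethylsulfanyl)-1-[(trimethylsilyl)oxy]ethene | CCS/C(O[Si](C)(C)C)=C\O[Si](C)(C)C(C)(C)C
F3 | step 3 | S-ethyl (2S,3R)-2-[(tert-butyldimethylsilyl)oxy]-3-hydroxy-5-(methoxycarbonyl)hex-5-enethioate | CCSC(=O)[C@@H](O[Si](C)(C)C(C)(C)C)[C@H](O)CC(=C)C(=O)OC
F4 | step 6 | methyl (4R,5S)-7-bromo-5-[(tert-butyldimethylsilyl)oxy]-2-methylidene-6-oxo-4-[(triethylsilyl)oxy]heptanoate | COC(=O)C(=C)C[C@@H](O[Si](CC)(CC)CC)[C@H](O[Si](C)(C)C(C)(C)C)C(=O)CBr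
F5 | step 6 | methyl (4R,5S)-7-bromo-5-[(tert-butyldimethylsilyl)oxy]-2,6-dioxo-4-[(triethylsilyl)oxy]heptanoate | COC(=O)C(=O)C[C@@H](O[Si](CC)(CC)CC)[C@H](O[Si](C)(C)C(C)(C)C)C(=O)CBr
F6 | step 9 | methyl (3S,4R,5R)-4-[(tert-butyldimethylsilyl)oxy]-3-hydroxy-5-[(triethylsilyl)oxy]cyclohex-1-ene-1-carboxylate | O[C@H]1C=C(C(=O)OC)C[C@@H](O[Si](CC)(CC)CC)[C@@H]1O[Si](C)(C)C(C)(C)C
F7 | step 9 | methyl (3R,4R,5R)-4-[(tert-butyldimethylsilyl)oxy]-3-{[(2E)-3-methylpent-2-enoyl]oxy}-5-[(triethylsilyl)oxy]cyclohex-1-ene-1-carboxylate | CC/C(C)=C/C(=O)O[C@@H]1C=C(C(=O)OC)C[C@@H](O[Si](CC)(CC)CC)[C@@H]1O[Si](C)(C)C(C)(C)C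
F8 | step 9 | methyl (3R,4S,5R)-4-[(tert-butyldimethylsilyl)oxy]-5-hydroxy-3-{[(2E)-3-methylpent-2-enoyl]oxy}cyclohex-1-ene-1-carboxylate | CC/C(C)=C/C(=O)O[C@@H]1C=C(C(=O)OC)C[C@@H](O)[C@@H]1O[Si](C)(C)C(C)(C)C
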